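## Retrosynthetic overview

1. The target is freed last from its hexakis‑silyl ether 15 by fluoride.
2. The oxolane (the only ring made, and made last) is cut at C3–C4 and C5–O1. The C3 α‑keto radical comes from dioxolanyl ketone 9 by light‑driven Cα–O cleavage and adds to silyl enol ether 13. The C2 oxygen closes the ring, and the ketal carbon C5 is reduced in the same pot.
3. Ketone 9 comes from ester 4 and an aryllithium through a Weinreb amide.
4. Ester 4 gets its C2–aryl bond by light‑driven Ir/Ni decarboxylative arylation of the D‑tartrate acetonide mono‑acid 2, trans to the surviving ester. This is the only source of chirality.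
5. Enol ether 13 comes from resorcinol and 3‑(4‑hydroxyphenyl)propanoic acid (Friedel–Crafts), then persilylation.

Assumption: the oxolane is numbered O1, C2 (4‑hydroxyphenyl), C3 (aroyl), C4 (4‑hydroxybenzyl), C5 (2,4‑dihydroxyphenyl); the given SMILES is then (2S,3S,4S,5S), all‑trans. TIPS = triisopropylsilyl. Compounds 1 and 3 are taken as catalogue items; 1 derives from D‑(−)‑tartaric acid (the natural L‑series would give the enantiomer).

## Route

Step 1
Reactants: 1 dimethyl (4S,5S)-2,2-dimethyl-1,3-dioxolane-4,5-dicarboxylate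
Product: 2 (4S,5S)-5-(methoxycarbonyl)-2,2-dimethyl-1,3-dioxolane-4-carboxylic acid
Conditions: KOH (1.0 equiv), MeOH, 0 °C to rt; then aq. HCl to pH 2
Reagents that add atoms: potassium hydroxide, [K+].[OH-]
Why: Mono‑saponification of a C2‑symmetric diester stops after one ester because the carboxylate formed deactivates the molecule towards a second hydroxide; neither stereocentre is touched.

Step 2
Reactants: 2 (4S,5S)-5-(methoxycarbonyl)-2,2-dimethyl-1,3-dioxolane-4-carboxylic acid; 3 (4-bromophenoxy)triisopropylsilane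
Product: 4 methyl (4S,5R)-2,2-dimethyl-5-[4-(triisopropylsilyloxy)phenyl]-1,3-dioxolane-4-carboxylate
Conditions: Ir[dF(CF3)ppy]2(dtbbpy)PF6 (1 mol%), NiCl2·glyme (10 mol%), dtbbpy (15 mol%), Cs2CO3 (1.5 equiv), DMF, 450 nm LEDs, rt
Reagents that add atoms: none
Why: Metallaphotoredox decarboxylative arylation of an α‑oxy acid: the dioxolanyl radical left after CO2 loss is taken up by the aryl–nickel species and coupled on the face anti to the neighbouring CO2Me, so the new benzylic centre (later C2) is set trans (5R) by the remaining tartrate centre.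

Step 3
Reactants: 5 4-bromobenzene-1,3-diol
Product: 6 [(4-bromo-1,3-phenylene)bis(oxy)]bis(triisopropylsilane)
Conditions: TIPSCl (2.4 equiv), imidazole (5 equiv), DMF, rt
Reagents that add atoms: chlorotriisopropylsilane, CC(C)[Si](Cl)(C(C)C)C(C)C
Why: Standard phenol silylation; the bulky TIPS group is chosen because it resists carbonate in DMF and anionic ortho O‑to‑C silyl migration.

Step 4
Reactants: 4 methyl (4S,5R)-2,2-dimethyl-5-[4-(triisopropylsilyloxy)phenyl]-1,3-dioxolane-4-carboxylate; 6 [(4-bromo-1,3-phenylene)bis(oxy)]bis(triisopropylsilane)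
Product: 9 [2,4-bis(triisopropylsilyloxy)phenyl][(4S,5R)-2,2-dimethyl-5-[4-(triisopropylsilyloxy)phenyl]-1,3-dioxolan-4-yl]methanone, via Weinreb amide 7 (not isolated), via aryllithium 8 (not isolated)
Conditions: MeNHOMe·HCl (1.5 equiv), iPrMgCl (3.0 equiv), THF, −20 °C; then 8 (1.4 equiv; from 6, n‑BuLi, THF, −78 °C) added at −78 °C, warm to −20 °C; aq. NH4Cl
Reagents that add atoms: none
Why: One‑pot Weinreb ketone synthesis: the ester is converted to the N‑methoxy‑N‑methylamide by the chloromagnesium amide, and the chelated tetrahedral adduct of the aryllithium (from Br/Li exchange) holds until quench, so no over‑addition; the benzylic centre is not acidic and is retained.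

Step 5
Reactants: 10 benzene-1,3-diol (resorcinol); 11 3-(4-hydroxyphenyl)propanoic acid
Product: 12 1-(2,4-dihydroxyphenyl)-3-(4-hydroxyphenyl)propan-1-one (davidigenin)
Conditions: BF3·OEt2 (neat), 90 °C, 2 h; aq. NaOAc work-up
Reagents that add atoms: none
Why: Friedel–Crafts (Nencki‑type) acylation of resorcinol by the free acid in BF3·OEt2 occurs at C4 (ortho to one OH, para to the other), giving the 2,4‑dihydroxyphenyl ketone directly.

Step 6
Reactants: 12 1-(2,4-dihydroxyphenyl)-3-(4-hydroxyphenyl)propan-1-one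
Product: 13 (Z)-{1-[2,4-bis(triisopropylsilyloxy)phenyl]-3-[4-(triisopropylsilyloxy)phenyl]prop-1-en-1-yl}oxy(triisopropyl)silane
Conditions: TIPSOTf (4.6 equiv), Et3N (7 equiv), CH2Cl2, 0 °C to rt
Reagents that add atoms: triisopropylsilyl trifluoromethanesulfonate, CC(C)[Si](OS(=O)(=O)C(F)(F)F)(C(C)C)C(C)C
Why: Silyl triflate/amine silylates the three phenols and soft‑enolises the aryl ketone to the thermodynamic Z silyl enol ether in one operation.

Step 7
Reactants: 9 [2,4-bis(triisopropylsilyloxy)phenyl][(4S,5R)-2,2-dimethyl-5-[4-(triisopropylsilyloxy)phenyl]-1,3-dioxolan-4-yl]methanone; 13 (Z)-{1-[2,4-bis(triisopropylsilyloxy)phenyl]-3-[4-(triisopropylsilyloxy)phenyl]prop-1-en-1-yl}oxy(triisopropyl)silane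
Product: 15 [2,4-bis(triisopropylsilyloxy)phenyl][(2S,3S,4S,5S)-5-[2,4-bis(triisopropylsilyloxy)phenyl]-2-[4-(triisopropylsilyloxy)phenyl]-4-[4-(triisopropylsilyloxy)benzyl]oxolan-3-yl]methanone, via silyl ketal 14 (not isolated)
Conditions: fac-Ir(ppy)3 (2 mol%), Mg(OTf)2 (1.2 equiv), 13 (1.5 equiv), MeCN/CH2Cl2 1:1, 450 nm LEDs, rt; then evaporate, CH2Cl2, Et3SiH (2 equiv), BF3·OEt2 (4 equiv), −40 to 0 °C
Reagents that add atoms: none
Why: Proposed new method: a redox‑neutral photocatalytic ketyl‑fragmentation (3+2) annulation — excited fac‑Ir(ppy)3 reduces the Mg‑chelated α‑alkoxy aryl ketone, the ketyl radical anion expels the acetonide Cα–O bond and the hemiketal alkoxide loses acetone, the electrophilic C3 α‑keto radical adds to the electron‑rich silyl enol ether at C4, the α‑silyloxybenzyl radical is oxidised by the tetravalent iridium complex (closing the cycle) and the C2 alkoxide traps the silyloxocarbenium ion to close the ring (closest known types: photoredox alkylation of silyl enol ethers by α‑bromo ketones to 1,4‑diketones, and single‑electron Cα–O cleavage of α‑oxygenated ketones); C2 keeps its C–O bond and configuration, then under BF3 the oxocarbenium ion equilibrates with its C4=C5 enol‑ether tautomer (C3–H there is allylic and α to the ketone) so C3 and C4 relax to trans,trans relative to the C2 aryl, and Et3SiH attacks the inside face of the all‑pseudoequatorial envelope, placing the C5 aryl trans to the benzyl group (also the thermodynamic outcome), giving the all‑trans (2S,3S,4S,5S) oxolane.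

Step 8
Reactants: 15 [2,4-bis(triisopropylsilyloxy)phenyl][(2S,3S,4S,5S)-5-[2,4-bis(triisopropylsilyloxy)phenyl]-2-[4-(triisopropylsilyloxy)phenyl]-4-[4-(triisopropylsilyloxy)benzyl]oxolan-3-yl]methanone
Product: 16 (2,4-dihydroxyphenyl)[(2S,3S,4S,5S)-5-(2,4-dihydroxyphenyl)-2-(4-hydroxyphenyl)-4-(4-hydroxybenzyl)oxolan-3-yl]methanone (target)
Conditions: Bu4NF (8 equiv), AcOH (8 equiv), THF, 0 °C to rt, argon; reversed-phase purification
Reagents that add atoms: none
Why: Fluoride‑mediated cleavage of aryl silyl ethers; buffering with AcOH keeps phenoxide and enolate concentrations low, so the β‑alkoxy ketone neither ring‑opens by E1cB nor epimerises, and the acid‑labile benzylic ethers are untouched.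

## Compound list

1 | dimethyl (4S,5S)-2,2-dimethyl-1,3-dioxolane-4,5-dicarboxylate [(+)-dimethyl 2,3-O-isopropylidene-D-tartrate] | COC(=O)[C@H]1OC(C)(C)O[C@@H]1C(=O)OC | starting material
2 | (4S,5S)-5-(methoxycarbonyl)-2,2-dimethyl-1,3-dioxolane-4-carboxylic acid | OC(=O)[C@H]1OC(C)(C)O[C@@H]1C(=O)OC | intermediate
3 | (4-bromophenoxy)triisopropylsilane | CC(C)[Si](Oc1ccc(Br)cc1)(C(C)C)C(C)C | starting material
4 | methyl (4S,5R)-2,2-dimethyl-5-[4-(triisopropylsilyloxy)phenyl]-1,3-dioxolane-4-carboxylate | CC(C)[Si](Oc1ccc(cc1)[C@H]2OC(C)(C)O[C@@H]2C(=O)OC)(C(C)C)C(C)C | intermediate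
5 | 4-bromobenzene-1,3-diol | Oc1ccc(Br)c(O)c1 | starting material
6 | [(4-bromo-1,3-phenylene)bis(oxy)]bis(triisopropylsilane) | CC(C)[Si](Oc1ccc(Br)c(O[Si](C(C)C)(C(C)C)C(C)C)c1)(C(C)C)C(C)C | intermediate
7 | (4S,5R)-N-methoxy-N,2,2-trimethyl-5-[4-(triisopropylsilyloxy)phenyl]-1,3-dioxolane-4-carboxamide (Weinreb amide) | CC(C)[Si](Oc1ccc(cc1)[C@H]2OC(C)(C)O[C@@H]2C(=O)N(C)OC)(C(C)C)C(C)C | intermediate
8 | [2,4-bis(triisopropylsilyloxy)phenyl]lithium | [Li]c1ccc(O[Si](C(C)C)(C(C)C)C(C)C)cc1O[Si](C(C)C)(C(C)C)C(C)C | intermediate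
9 | [2,4-bis(triisopropylsilyloxy)phenyl][(4S,5R)-2,2-dimethyl-5-[4-(triisopropylsilyloxy)phenyl]-1,3-dioxolan-4-yl]methanone | CC(C)[Si](Oc1ccc(cc1)[C@H]2OC(C)(C)O[C@@H]2C(=O)c3ccc(O[Si](C(C)C)(C(C)C)C(C)C)cc3O[Si](C(C)C)(C(C)C)C(C)C)(C(C)C)C(C)C | intermediate
10 | benzene-1,3-diol (resorcinol) | Oc1cccc(O)c1 | starting material
11 | 3-(4-hydroxyphenyl)propanoic acid | OC(=O)CCc1ccc(O)cc1 | starting material
12 | 1-(2,4-dihydroxyphenyl)-3-(4-hydroxyphenyl)propan-1-one (davidigenin) | O=C(CCc1ccc(O)cc1)c1ccc(O)cc1O | intermediate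
13 | (Z)-{1-[2,4-bis(triisopropylsilyloxy)phenyl]-3-[4-(triisopropylsilyloxy)phenyl]prop-1-en-1-yl}oxy(triisopropyl)silane | CC(C)[Si](O/C(=C\Cc1ccc(O[Si](C(C)C)(C(C)C)C(C)C)cc1)c1ccc(O[Si](C(C)C)(C(C)C)C(C)C)cc1O[Si](C(C)C)(C(C)C)C(C)C)(C(C)C)C(C)C | intermediate
14 | [2,4-bis(triisopropylsilyloxy)phenyl][(2S)-5-[2,4-bis(triisopropylsilyloxy)phenyl]-2-[4-(triisopropylsilyloxy)phenyl]-4-[4-(triisopropylsilyloxy)benzyl]-5-(triisopropylsilyloxy)oxolan-3-yl]methanone (cyclic silyl ketal; epimer mixture at C3, C4, C5; its ring‑opened γ‑silyloxy ketone isomer converges) | O=C(c1ccc(O[Si](C(C)C)(C(C)C)C(C)C)cc1O[Si](C(C)C)(C(C)C)C(C)C)C1C(Cc2ccc(O[Si](C(C)C)(C(C)C)C(C)C)cc2)C(O[Si](C(C)C)(C(C)C)C(C)C)(c2ccc(O[Si](C(C)C)(C(C)C)C(C)C)cc2O[Si](C(C)C)(C(C)C)C(C)C)O[C@@H]1c1ccc(O[Si](C(C)C)(C(C)C)C(C)C)cc1 | intermediate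
15 | [2,4-bis(triisopropylsilyloxy)phenyl][(2S,3S,4S,5S)-5-[2,4-bis(triisopropylsilyloxy)phenyl]-2-[4-(triisopropylsilyloxy)phenyl]-4-[4-(triisopropylsilyloxy)benzyl]oxolan-3-yl]methanone | O=C(c1ccc(O[Si](C(C)C)(C(C)C)C(C)C)cc1O[Si](C(C)C)(C(C)C)C(C)C)[C@H]1[C@H](Cc2ccc(O[Si](C(C)C)(C(C)C)C(C)C)cc2)[C@@H](c2ccc(O[Si](C(C)C)(C(C)C)C(C)C)cc2O[Si](C(C)C)(C(C)C)C(C)C)O[C@@H]1c1ccc(O[Si](C(C)C)(C(C)C)C(C)C)cc1 | intermediate
16 | (2,4-dihydroxyphenyl)[(2S,3S,4S,5S)-5-(2,4-dihydroxyphenyl)-2-(4-hydroxyphenyl)-4-(4-hydroxybenzyl)oxolan-3-yl]methanone | O=C(c1ccc(O)cc1O)[C@H]1[C@H](Cc2ccc(O)cc2)[C@@H](c2ccc(O)cc2O)O[C@@H]1c1ccc(O)cc1 | target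

## Step count and risk

Total steps: 8. Longest linear sequence: 5 (steps 1, 2, 4, 7, 8).

Most likely to fail:

**Step 7 (the proposed new annulation).** The risks are:
- the electron‑rich ketone may be too hard to reduce even when Mg‑bound;
- the α‑keto radical may simply be reduced to the aldol;
- the C3–C4 bond joins two hindered secondary carbons;
- equilibration at C3/C4 may be incomplete;
- the 2,4‑dioxygenated benzylic C5–O bond may be over‑reduced by excess silane.

Fallback by known chemistry, setting out from ketone 9 and returning at 15: SmI2 (2.2 equiv) in THF/MeOH at −78 °C performs the established divalent‑samarium cleavage of the α C–O bond (acetone is lost) to give (3S)-1-[2,4-bis(triisopropylsilyloxy)phenyl]-3-hydroxy-3-[4-(triisopropylsilyloxy)phenyl]propan-1-one F3. TESOTf/Et3N converts it to the bis(triethylsilyl) enol ether F4. NBS in THF at −78 °C gives the α‑bromo‑β‑(triethylsilyloxy) ketone F5. The well‑established photoredox alkylation of a silyl enol ether by an α‑bromo ketone (F5 with 13, fac‑Ir(ppy)3, DMF, blue LEDs) gives the 1,4‑diketone F6. Et3SiH/BF3·OEt2 reductive cycloetherification with equilibration, as practised for oxolane lignans, then delivers 15.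

**Step 2 (decarboxylative arylation).** The electron‑rich aryl bromide is a slow partner for nickel, the acid carries a β‑ester, and base could erode the trans ratio or epimerise 2. Fallback, setting out from acid 2 and returning at 4: esterify 2 with N‑hydroxyphthalimide (DIC, DMAP, CH2Cl2) to the redox‑active N‑hydroxyphthalimide ester F1. Couple it without light (NiCl2·glyme, dtbbpy, THF/DMF, rt) with [4-(triisopropylsilyloxy)phenyl]zinc chloride F2, prepared from 3 by n‑BuLi exchange and ZnCl2. This decarboxylative Negishi arylation gives the same trans ester 4.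

**Step 8 (global desilylation).** Six phenols are released next to a β‑alkoxy ketone and two benzylic ethers. Phenoxide‑driven ring opening, chromanone formation from the 2‑hydroxyaroyl unit, or air oxidation could erode the product. Fallback, setting out from 15 and returning at 16: run the desilylation in the presence of Ac2O (Bu4NF, Ac2O, THF, 0 °C) so each phenoxide is acetylated as it forms, giving the stable, silica‑purifiable hexaacetate F7. Cleave the aryl acetates by ammonolysis (NH3 in MeOH, 0 °C, argon) to 16.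

Further compounds

F1 | step 2 | 4-(1,3-dioxoisoindolin-2-yl) 5-methyl (4S,5S)-2,2-dimethyl-1,3-dioxolane-4,5-dicarboxylate | O=C1c2ccccc2C(=O)N1OC(=O)[C@H]1OC(C)(C)O[C@@H]1C(=O)OC
F2 | step 2 | [4-(triisopropylsilyloxy)phenyl]zinc chloride | Cl[Zn]c1ccc(O[Si](C(C)C)(C(C)C)C(C)C)cc1
F3 | step 7 | (3S)-1-[2,4-bis(triisopropylsilyloxy)phenyl]-3-hydroxy-3-[4-(triisopropylsilyloxy)phenyl]propan-1-one | CC(C)[Si](Oc1ccc(cc1)[C@H](CC(=O)c2ccc(O[Si](C(C)C)(C(C)C)C(C)C)cc2O[Si](C(C)C)(C(C)C)C(C)C)O)(C(C)C)C(C)C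
F4 | step 7 | (Z,3S)-1-[2,4-bis(triisopropylsilyloxy)phenyl]-1,3-bis(triethylsilyloxy)-3-[4-(triisopropylsilyloxy)phenyl]prop-1-ene | CC[Si](CC)(CC)O/C(=C\[C@H](O[Si](CC)(CC)CC)c1ccc(O[Si](C(C)C)(C(C)C)C(C)C)cc1)c1ccc(O[Si](C(C)C)(C(C)C)C(C)C)cc1O[Si](C(C)C)(C(C)C)C(C)C
F5 | step 7 | (3R)-2-bromo-1-[2,4-bis(triisopropylsilyloxy)phenyl]-3-(triethylsilyloxy)-3-[4-(triisopropylsilyloxy)phenyl]propan-1-one (C2 epimers) | CC(C)[Si](Oc1ccc(cc1)[C@H](C(Br)C(=O)c2ccc(O[Si](C(C)C)(C(C)C)C(C)C)cc2O[Si](C(C)C)(C(C)C)C(C)C)O[Si](CC)(CC)CC)(C(C)C)C(C)C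
F6 | step 7 | 1,4-bis[2,4-bis(triisopropylsilyloxy)phenyl]-2-[(S)-(triethylsilyloxy)[4-(triisopropylsilyloxy)phenyl]methyl]-3-[4-(triisopropylsilyloxy)benzyl]butane-1,4-dione (C2/C3 epimers) | CC(C)[Si](Oc1ccc(cc1)[C@@H](O[Si](CC)(CC)CC)C(C(=O)c2ccc(O[Si](C(C)C)(C(C)C)C(C)C)cc2O[Si](C(C)C)(C(C)C)C(C)C)C(Cc2ccc(O[Si](C(C)C)(C(C)C)C(C)C)cc2)C(=O)c2ccc(O[Si](C(C)C)(C(C)C)C(C)C)cc2O[Si](C(C)C)(C(C)C)C(C)C)(C(C)C)C(C)C
F7 | step 8 | hexaacetate of 16: (2,4-diacetoxyphenyl)[(2S,3S,4S,5S)-5-(2,4-diacetoxyphenyl)-2-(4-acetoxyphenyl)-4-(4-acetoxybenzyl)oxolan-3-yl]methanone | O=C(c1ccc(OC(C)=O)cc1OC(C)=O)[C@H]1[C@H](Cc2ccc(OC(C)=O)cc2)[C@@H](c2ccc(OC(C)=O)cc2OC(C)=O)O[C@@H]1c1ccc(OC(C)=O)cc1
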